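**Assumption:** (S)-4-hydroxycyclopent-2-en-1-one is bought enantiopure; the carbinol centre that later becomes the C2 ketone is carried as an epimer mixture. The route is a paper plan and has not been run. Target numbering: bicyclo[3.2.1]oct-3-ene-2,8-dione, C4 styryl, C6 3,5-dihydroxyphenyl, C7 4-hydroxyphenyl, (1R,5S,6R,7R).

## Retrosynthetic overview

1. The target (22) ⇐ tetra-O-methyl ether 21 ⇐ C2 allylic silyl ether 19 (oxidation, then global demethylation last).
2. The cyclohexenone ring is closed last: the C4–C5 bond forms by Au(I) 6-endo-dig attack of a cyclopentanone silyl enol ether on the enyne side chain (18 → 19). The tether forces the bridge onto the face already fixed at C1.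
3. Cyclopentanone 16 comes from a one-pot three-component union of enone 7, 4-MeOC6H4MgBr/Cu (C7 aryl, anti to C6 aryl) and enynal 15 (aldol at C1, anti to C7 aryl).
4. 7 ⇐ (S)-4-hydroxycyclopentenone + arylboronate 3 (Rh 1,4-addition anti to OTBS, then β-elimination). 15 ⇐ propargyl alcohol + (E)-1,2-dichloroethene + 4-bromophenol (Sonogashira, Suzuki, oxidation).
5. Ring order: purchased cyclopentenone ring first, bridging cyclohexenone second.

## Route

**Step 1**
Reactants: 1 resorcinol
Product: 2 1,3-dimethoxybenzene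
Conditions: MeI, K2CO3, acetone, reflux
Reagents that add atoms: iodomethane, CI
Why: Williamson O-methylation masks both phenols as ethers that survive every later step.

**Step 2**
Reactants: 2 1,3-dimethoxybenzene
Product: 3 2-(3,5-dimethoxyphenyl)-4,4,5,5-tetramethyl-1,3,2-dioxaborolane
Conditions: [Ir(OMe)(cod)]2 (1.5 mol %), dtbpy, B2pin2, THF, 80 °C
Reagents that add atoms: bis(pinacolato)diboron, CC1(C)OB(OC1(C)C)B1OC(C)(C)C(C)(C)O1
Why: Ir-catalysed C–H borylation is sterically controlled and selects C5, the only position not ortho to a methoxy group.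

**Step 3**
Reactants: 4 (S)-4-hydroxycyclopent-2-en-1-one
Product: 5 (S)-4-(tert-butyldimethylsilyloxy)cyclopent-2-en-1-one
Conditions: TBSCl, imidazole, CH2Cl2, 0 °C → rt
Reagents that add atoms: TBSCl, CC(C)(C)[Si](C)(C)Cl
Why: Silylation gives a bulky, non-coordinating group that directs the next addition to the opposite face.

**Step 4**
Reactants: 5 (S)-4-(TBSO)cyclopent-2-en-1-one; 3 arylboronate
Product: 6 (3R,4S)-4-(TBSO)-3-(3,5-dimethoxyphenyl)cyclopentan-1-one (trans)
Conditions: [Rh(cod)OH]2 (2.5 mol %), dioxane/H2O 10:1, 35 °C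
Reagents that add atoms: none
Why: Hayashi–Miyaura Rh-catalysed 1,4-addition delivers the aryl group anti to the OTBS group, setting the future C6 centre; mild base-free conditions avoid premature elimination and double arylation.

**Step 5**
Reactants: 6 trans-3-aryl-4-silyloxycyclopentanone
Product: 7 (S)-4-(3,5-dimethoxyphenyl)cyclopent-2-en-1-one
Conditions: DBU (1.1 equiv), CH2Cl2, −20 → 0 °C, AcOH quench
Reagents that add atoms: none
Why: E1cB β-elimination of silanolate gives the enone with the aryl stereocentre now γ; low temperature and a short reaction time are used to avoid γ-deprotonation, which would racemise or isomerise it.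

**Step 6**
Reactants: 8 4-bromophenol
Product: 9 4-bromoanisole
Conditions: MeI, K2CO3, acetone, reflux
Reagents that add atoms: iodomethane, CI
Why: Williamson O-methylation protects the phenol before organometallic chemistry.

**Step 7**
Reactants: 9 4-bromoanisole
Product: 10 4-methoxyphenylboronic acid
Conditions: n-BuLi, THF, −78 °C; B(OiPr)3; aq HCl
Reagents that add atoms: triisopropyl borate, CC(C)OB(OC(C)C)OC(C)C; water, O
Why: Br/Li exchange followed by borate quench and hydrolysis is the standard boronic acid synthesis.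

**Step 8**
Reactants: 11 propargyl alcohol; 12 (E)-1,2-dichloroethene (5 equiv)
Product: 13 (E)-5-chloropent-4-en-2-yn-1-ol
Conditions: Pd(PPh3)4 (5 mol %), CuI (10 mol %), n-BuNH2, Et2O, rt
Reagents that add atoms: none
Why: Sonogashira mono-coupling with excess dihalide proceeds with retention of the E geometry.

**Step 9**
Reactants: 13 (E)-chloroenynol; 10 4-methoxyphenylboronic acid
Product: 14 (E)-5-(4-methoxyphenyl)pent-4-en-2-yn-1-ol
Conditions: Pd(OAc)2 (3 mol %), SPhos (6 mol %), K3PO4, THF/H2O, 50 °C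
Reagents that add atoms: none
Why: Suzuki–Miyaura coupling of the activated alkenyl chloride is stereoretentive and tolerates the free alcohol.

**Step 10**
Reactants: 14 enynol
Product: 15 (E)-5-(4-methoxyphenyl)pent-4-en-2-ynal
Conditions: activated MnO2, CH2Cl2, rt (use at once)
Reagents that add atoms: none
Why: MnO2 selectively oxidises the propargylic alcohol to the ynal.

**Step 11**
Reactants: 7 (S)-4-aryl-cyclopentenone; 9 4-bromoanisole (as its Grignard); 15 enynal
Product: 16 (2R,3R,4S)-4-(3,5-dimethoxyphenyl)-2-[(E)-1-hydroxy-5-(4-methoxyphenyl)pent-4-en-2-yn-1-yl]-3-(4-methoxyphenyl)cyclopentan-1-one (2,3-trans, 3,4-trans; carbinol epimers)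
Conditions: 9, Mg, THF → ArMgBr (1.1 equiv); CuBr·SMe2 (10 mol %), 7, THF, −78 → −40 °C; then 15 (1.4 equiv), −78 °C; aq NH4Cl
Reagents that add atoms: none
Why: Cu-catalysed conjugate addition puts the anisyl group anti to the C4 aryl (future C7), and the regiodefined magnesium enolate then undergoes aldol addition to the ynal anti to the new aryl (future C1), a Noyori-type three-component coupling.

**Step 12**
Reactants: 16 aldol adduct
Product: 17 (2R,3R,4S)-2-[(E)-1-(TBSO)-5-(4-methoxyphenyl)pent-4-en-2-yn-1-yl]-4-(3,5-dimethoxyphenyl)-3-(4-methoxyphenyl)cyclopentan-1-one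
Conditions: TBSOTf, 2,6-lutidine, CH2Cl2, −78 °C
Reagents that add atoms: TBSOTf, CC(C)(C)[Si](C)(C)OS(=O)(=O)C(F)(F)F
Why: Low-temperature silylation blocks retro-aldol and keeps the side-chain carbon at the alcohol level so that C2 of the ring stays configurationally stable.

**Step 13**
Reactants: 17 silyl-protected ketone
Product: 18 (3R,4R,5R)-1-(TBSO)-5-[(E)-1-(TBSO)-5-(4-methoxyphenyl)pent-4-en-2-yn-1-yl]-3-(3,5-dimethoxyphenyl)-4-(4-methoxyphenyl)cyclopent-1-ene
Conditions: LiHMDS, THF, −78 °C; TBSCl, HMPA, −78 → −20 °C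
Reagents that add atoms: TBSCl, CC(C)(C)[Si](C)(C)Cl
Why: Kinetic deprotonation takes the unhindered CH2 rather than the tertiary α-CH, giving the distal enol ether without touching the existing stereocentres.

**Step 14**
Reactants: 18 silyl enol ether–enyne
Product: 19 (1R,5S,6R,7R)-2-(TBSO)-6-(3,5-dimethoxyphenyl)-7-(4-methoxyphenyl)-4-[(E)-2-(4-methoxyphenyl)ethenyl]bicyclo[3.2.1]oct-3-en-8-one (C2 epimers)
Conditions: [JohnPhosAu(NCMe)]SbF6 (5 mol %), i-PrOH (1.5 equiv), CH2Cl2, rt
Reagents that add atoms: none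
Why: Au(I)-catalysed 6-endo-dig carbocyclisation (Conia-ene type) attacks the distal alkyne carbon, which is the one stabilised by the electron-rich styryl group; the tether can only reach the enol ether from its own face, which sets C5, and protodeauration leaves the C3=C4 alkene and the C8 ketone.

**Step 15**
Reactants: 19 bicyclic silyl ether
Product: 20 (1R,5S,6R,7R)-2-hydroxy-6-(3,5-dimethoxyphenyl)-7-(4-methoxyphenyl)-4-[(E)-2-(4-methoxyphenyl)ethenyl]bicyclo[3.2.1]oct-3-en-8-one (C2 epimers)
Conditions: TBAF, AcOH, THF, 0 °C → rt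
Reagents that add atoms: none
Why: Buffered fluoride desilylation frees the allylic alcohol; retro-aldol is impossible because it would need a bridgehead enolate.

**Step 16**
Reactants: 20 allylic alcohol
Product: 21 (1R,5S,6R,7R)-6-(3,5-dimethoxyphenyl)-7-(4-methoxyphenyl)-4-[(E)-2-(4-methoxyphenyl)ethenyl]bicyclo[3.2.1]oct-3-ene-2,8-dione
Conditions: Dess–Martin periodinane, NaHCO3, CH2Cl2, 0 °C → rt
Reagents that add atoms: none
Why: Dess–Martin oxidation converts both C2 epimers to the enone; the resulting bridged 1,3-diketone cannot enolise, so C1 is not at risk.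

**Step 17**
Reactants: 21 tetra-O-methyl derivative of the target
Product: 22 target
Conditions: BBr3 (10 equiv), CH2Cl2, −78 → 0 °C; ice-water quench
Reagents that add atoms: none
Why: Lewis-acid ether cleavage removes all four aryl methyl ethers; no stereocentre is epimerisable because C1 and C5 are bridgeheads and C6 and C7 are not α to a carbonyl.

## Compound list

1 | resorcinol | Oc1cccc(O)c1 | starting material
2 | 1,3-dimethoxybenzene | COc1cccc(OC)c1 | intermediate
3 | 2-(3,5-dimethoxyphenyl)-4,4,5,5-tetramethyl-1,3,2-dioxaborolane | COc1cc(OC)cc(c1)B1OC(C)(C)C(C)(C)O1 | intermediate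
4 | (S)-4-hydroxycyclopent-2-en-1-one | O=C1C=C[C@@H](O)C1 | starting material
5 | (S)-4-(tert-butyldimethylsilyloxy)cyclopent-2-en-1-one | O=C1C=C[C@@H](O[Si](C)(C)C(C)(C)C)C1 | intermediate
6 | (3R,4S)-4-(TBSO)-3-(3,5-dimethoxyphenyl)cyclopentan-1-one | O=C1C[C@H](c2cc(OC)cc(OC)c2)[C@@H](O[Si](C)(C)C(C)(C)C)C1 | intermediate
7 | (S)-4-(3,5-dimethoxyphenyl)cyclopent-2-en-1-one | O=C1C=C[C@@H](c2cc(OC)cc(OC)c2)C1 | intermediate
8 | 4-bromophenol | Oc1ccc(Br)cc1 | starting material
9 | 4-bromoanisole | COc1ccc(Br)cc1 | intermediate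
10 | 4-methoxyphenylboronic acid | COc1ccc(B(O)O)cc1 | intermediate
11 | propargyl alcohol | OCC#C | starting material
12 | (E)-1,2-dichloroethene | Cl/C=C/Cl | starting material
13 | (E)-5-chloropent-4-en-2-yn-1-ol | OCC#C/C=C/Cl | intermediate
14 | (E)-5-(4-methoxyphenyl)pent-4-en-2-yn-1-ol | OCC#C/C=C/c1ccc(OC)cc1 | intermediate
15 | (E)-5-(4-methoxyphenyl)pent-4-en-2-ynal | O=CC#C/C=C/c1ccc(OC)cc1 | intermediate
16 | (2R,3R,4S)-4-(3,5-dimethoxyphenyl)-2-[(E)-1-hydroxy-5-(4-methoxyphenyl)pent-4-en-2-yn-1-yl]-3-(4-methoxyphenyl)cyclopentan-1-one | OC(C#C/C=C/c1ccc(OC)cc1)[C@@H]1C(=O)C[C@H](c2cc(OC)cc(OC)c2)[C@H]1c1ccc(OC)cc1 | intermediate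
17 | TBS ether of 16 | CC(C)(C)[Si](C)(C)OC(C#C/C=C/c1ccc(OC)cc1)[C@@H]1C(=O)C[C@H](c2cc(OC)cc(OC)c2)[C@H]1c1ccc(OC)cc1 | intermediate
18 | (3R,4R,5R)-1-(TBSO)-5-[(E)-1-(TBSO)-5-(4-methoxyphenyl)pent-4-en-2-yn-1-yl]-3-(3,5-dimethoxyphenyl)-4-(4-methoxyphenyl)cyclopent-1-ene | CC(C)(C)[Si](C)(C)OC(C#C/C=C/c1ccc(OC)cc1)[C@@H]1C(O[Si](C)(C)C(C)(C)C)=C[C@H](c2cc(OC)cc(OC)c2)[C@H]1c1ccc(OC)cc1 | intermediate
19 | (1R,5S,6R,7R)-2-(TBSO)-6-(3,5-dimethoxyphenyl)-7-(4-methoxyphenyl)-4-[(E)-2-(4-methoxyphenyl)ethenyl]bicyclo[3.2.1]oct-3-en-8-one | CC(C)(C)[Si](C)(C)OC1C=C(/C=C/c2ccc(OC)cc2)[C@H]2C(=O)[C@@H]1[C@H](c1ccc(OC)cc1)[C@H]2c1cc(OC)cc(OC)c1 | intermediate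
20 | (1R,5S,6R,7R)-2-hydroxy-6-(3,5-dimethoxyphenyl)-7-(4-methoxyphenyl)-4-[(E)-2-(4-methoxyphenyl)ethenyl]bicyclo[3.2.1]oct-3-en-8-one | OC1C=C(/C=C/c2ccc(OC)cc2)[C@H]2C(=O)[C@@H]1[C@H](c1ccc(OC)cc1)[C@H]2c1cc(OC)cc(OC)c1 | intermediate
21 | (1R,5S,6R,7R)-6-(3,5-dimethoxyphenyl)-7-(4-methoxyphenyl)-4-[(E)-2-(4-methoxyphenyl)ethenyl]bicyclo[3.2.1]oct-3-ene-2,8-dione | O=C1C=C(/C=C/c2ccc(OC)cc2)[C@H]2C(=O)[C@@H]1[C@H](c1ccc(OC)cc1)[C@H]2c1cc(OC)cc(OC)c1 | intermediate
22 | (1R,5S,6R,7R)-6-(3,5-dihydroxyphenyl)-7-(4-hydroxyphenyl)-4-[(E)-2-(4-hydroxyphenyl)ethenyl]bicyclo[3.2.1]oct-3-ene-2,8-dione | O=C1C=C(/C=C/c2ccc(O)cc2)[C@H]2C(=O)[C@@H]1[C@H](c1ccc(O)cc1)[C@H]2c1cc(O)cc(O)c1 | target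

## Summary

**Total steps:** 17

**Longest linear sequence:** 11 (steps 1, 2, 4, 5, 11–17; equally 6, 7, 9, 10, 11–17)

**Steps most likely to fail**

- **Step 14 (Au 6-endo-dig closure).** The new bond forms cis to the neighbouring C6 aryl, and 5-exo closure or simple protodesilylation may compete. Fallback: replace the alkyne cyclisation by a bridged aldol. Run step 11 with (E)-5-(4-methoxyphenyl)-3-(triethylsilyloxy)pent-4-enal instead of 15, unmask and oxidise that allylic alcohol to the styryl ketone, close C5–C4 by pyrrolidine/AcOH enamine aldol of the cyclopentanone onto it, then oxidise C2–OH and dehydrate (E1cB) to 21.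
- **Step 11 (three-component union).** Grignard 1,2-addition or γ-deprotonation of 7, and side reactions of the ynal with residual organocopper, can erode yield and selectivity. Fallback: split the union. Run the Cu-catalysed aryl addition with TMSCl, isolate the regiodefined silyl enol ether, and join it to 15 by a BF3·OEt2 Mukaiyama aldol (ynal optionally as its Co2(CO)6 complex).
- **Step 17 (global BBr3 demethylation).** The dienone and the strained, non-enolisable β-diketone may not tolerate excess BBr3 or the quench (bromide addition, retro-Claisen). Fallback: change the protecting-group plan. Carry all four phenols as TIPS ethers from steps 1 and 6, with the C2 alcohol as a TES ether removed by PPTS/MeOH before oxidation, so the last step is buffered TBAF/AcOH desilylation.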